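**Plan**

- Retrosynthesis: the four O-silyl groups come off last; before that, both aryl C1–CH2 bonds of the central CH2–O–CH2 unit are cut in one disconnection, giving two identical arylmagnesium units and a two-carbon, one-oxygen bis-electrophile.
- Enabling feature: each ring carries CH2O at C1, Br at C2 and C3, OH at C4 and C5 and H at C6, and the two identical rings hang by C1 on the CH2–O–CH2 linchpin. In an O-protected 3,4-dibromocatechol the only C–H next to bromine is exactly the future C1.
- Forward: 2,3-dibromophenol is ortho-formylated, Dakin-oxidised to 3,4-dibromocatechol and bis-silylated. The arene is metalated next to bromine, two arylmagnesiums are joined through bis(chloromethyl) ether, and fluoride frees the four phenols.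
- No ring is formed: both benzene rings come from the starting phenol, and the chain is joined in one operation that makes both C–C bonds.
- Stereochemistry: the target has no stereocentre and no stereogenic double bond, so nothing has to be controlled.

Key step: step 4

Remark on the chemistry: the phenols are carried as tert-butyldimethylsilyl ethers, because Lewis acids strong enough to cleave aryl methyl ethers (BBr3 and the like) would also cleave the dibenzyl ether, whereas fluoride does not. The arylmagnesium is reached by lithiation with a hindered lithium amide and transmetalation, because a magnesium amide alone is expected to be too slow on an arene activated only by bromine.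

Assumption: paraformaldehyde is drawn as monomeric formaldehyde. Bis(chloromethyl) ether, a regulated carcinogen, is handled as a solution in a closed system and residues are destroyed with aqueous ammonia.

**Step 1**
Reactants: 1 2,3-dibromophenol; 2 paraformaldehyde (formaldehyde)
Product: 4 3,4-dibromo-2-hydroxybenzaldehyde, via hydroxymethylphenol 3 (not isolated)
Conditions: MgCl2, Et3N, (CH2O)n, MeCN, reflux; aq. HCl
Reagents that add atoms: none
Why: Casnati–Skattebøl ortho-formylation, in which the magnesium phenoxide delivers formaldehyde to the only free ortho carbon (the other ortho carbon bears bromine) to give the benzylic alkoxide of 3, which a second formaldehyde oxidises by hydride transfer, as is well known for 2-bromophenol.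

**Step 2**
Reactants: 4 3,4-dibromo-2-hydroxybenzaldehyde
Product: 6 3,4-dibromobenzene-1,2-diol (3,4-dibromocatechol), via aryl formate 5 (not isolated)
Conditions: 30% aq. H2O2, NaOH, H2O/THF, 0 °C → rt, N2; then aq. HCl
Reagents that add atoms: hydrogen peroxide, OO
Why: Dakin oxidation, in which hydroperoxide adds to the aldehyde of the ortho-hydroxybenzaldehyde, aryl migration gives formate 5 and hydroxide cleaves it in the flask, the same conversion that turns 3-bromosalicylaldehyde into 3-bromocatechol.

**Step 3**
Reactants: 6 3,4-dibromobenzene-1,2-diol
Product: 7 1,2-dibromo-3,4-bis(tert-butyldimethylsilyloxy)benzene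
Conditions: TBSCl (2.5 equiv), imidazole, DMF, rt → 40 °C
Reagents that add atoms: tert-butyldimethylsilyl chloride, CC(C)(C)[Si](C)(C)Cl
Why: standard imidazole-promoted O-silylation of both phenols, giving bulky silyl ethers that tolerate amide bases and Grignard reagents, do not direct metalation, shield the neighbouring C–H and are later removed by fluoride without touching the dibenzyl ether.

**Step 4**
Reactants: 7 1,2-dibromo-3,4-bis(tert-butyldimethylsilyloxy)benzene (two molecules); 8 bis(chloromethyl) ether
Product: 12 bis[2,3-dibromo-4,5-bis(tert-butyldimethylsilyloxy)benzyl] ether, via aryllithium 9 (not isolated), via arylmagnesium bromide 10 (not isolated), via chloromethyl benzyl ether 11 (not isolated)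
Conditions: lithium 2,2,6,6-tetramethylpiperidide (LiTMP, from TMPH and n-BuLi; 1.0 equiv per 7), THF, −78 °C; MgBr2·OEt2, −78 °C; 8 (0.45 equiv per 7), −78 → 0 °C; aq. NH4Cl/NH3
Reagents that add atoms: none
Why: LiTMP removes C6–H of 7, the only ring proton next to bromine, which the adjacent bromine and the second bromine meta to it acidify, while C5–H lies beside a bulky silyl ether that neither acidifies much nor lets the hindered amide approach; the closest known reaction type is the low-temperature lithiation of 1,2-dibromoarenes ortho to bromine with lithium amides. Transmetalation of aryllithium 9 with MgBr2 at −78 °C gives arylmagnesium bromide 10, which at or below 0 °C should neither pass bromine along the ring nor lose MgBr2 to an aryne. Each C–Cl bond of 8 ionises with magnesium assistance to an oxocarbenium ion that the aryl–magnesium bond captures, the known alkylation of aryl Grignard reagents by chloromethyl ethers; the first product 11 is again an α-chloro ether, so the second arylmagnesium enters in the same way and both aryl C1–CH2 bonds form in one flask. No ring closes and no stereocentre is formed. The step needs site selectivity in the metalation, secured as described, and complete double substitution, secured by making 8 the limiting component so that no 11 survives. The liberated TMPH is too hindered to compete for the electrophile at low temperature, and the aryl bromides and silyl ethers are inert to all reagents used.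

**Step 5**
Reactants: 12 bis[2,3-dibromo-4,5-bis(tert-butyldimethylsilyloxy)benzyl] ether
Product: 13 bis(2,3-dibromo-4,5-dihydroxybenzyl) ether
Conditions: Bu4NF (TBAF), AcOH, THF, 0 °C, N2; pH 5 phosphate buffer work-up
Reagents that add atoms: none
Why: fluoride-driven Si–O cleavage of aryl silyl ethers, buffered with acetic acid so that the liberated catechols stay protonated and no para-phenoxide remains to expel the benzylic oxygen as a quinone methide or to be oxidised by air, while aryl bromides and the dibenzyl ether do not react with Bu4NF.

**Compound list**

1 | 2,3-dibromophenol | Oc1cccc(Br)c1Br | starting material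
2 | paraformaldehyde (formaldehyde) | C=O | starting material
3 | 2,3-dibromo-6-(hydroxymethyl)phenol (as its magnesium salt, formed in the flask) | OCc1ccc(Br)c(Br)c1O | intermediate
4 | 3,4-dibromo-2-hydroxybenzaldehyde | O=Cc1ccc(Br)c(Br)c1O | intermediate
5 | 3,4-dibromo-2-hydroxyphenyl formate (formed in the flask) | O=COc1ccc(Br)c(Br)c1O | intermediate
6 | 3,4-dibromobenzene-1,2-diol (3,4-dibromocatechol) | Oc1ccc(Br)c(Br)c1O | intermediate
7 | 1,2-dibromo-3,4-bis(tert-butyldimethylsilyloxy)benzene | CC(C)(C)[Si](C)(C)Oc1ccc(Br)c(Br)c1O[Si](C)(C)C(C)(C)C | intermediate
8 | bis(chloromethyl) ether | ClCOCCl | starting material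
9 | [2,3-dibromo-4,5-bis(tert-butyldimethylsilyloxy)phenyl]lithium (formed in the flask) | [Li]c1cc(O[Si](C)(C)C(C)(C)C)c(O[Si](C)(C)C(C)(C)C)c(Br)c1Br | intermediate
10 | [2,3-dibromo-4,5-bis(tert-butyldimethylsilyloxy)phenyl]magnesium bromide (formed in the flask) | Br[Mg]c1cc(O[Si](C)(C)C(C)(C)C)c(O[Si](C)(C)C(C)(C)C)c(Br)c1Br | intermediate
11 | 2,3-dibromo-1-[(chloromethoxy)methyl]-4,5-bis(tert-butyldimethylsilyloxy)benzene (formed in the flask) | ClCOCc1cc(O[Si](C)(C)C(C)(C)C)c(O[Si](C)(C)C(C)(C)C)c(Br)c1Br | intermediate
12 | bis[2,3-dibromo-4,5-bis(tert-butyldimethylsilyloxy)benzyl] ether | CC(C)(C)[Si](C)(C)Oc1cc(COCc2cc(O[Si](C)(C)C(C)(C)C)c(O[Si](C)(C)C(C)(C)C)c(Br)c2Br)c(Br)c(Br)c1O[Si](C)(C)C(C)(C)C | intermediate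
13 | bis(2,3-dibromo-4,5-dihydroxybenzyl) ether | Oc1cc(COCc2cc(O)c(O)c(Br)c2Br)c(Br)c(Br)c1O | target

**Total step count:** 5
**Longest linear sequence:** 5 steps (1 → 13)

**Steps most likely to fail**

Step 4. The deprotonation may stay incomplete, bromine may migrate around the ring at the aryllithium stage (halogen dance), metal bromide may be lost to an aryne before or after transmetalation, and amide or amine may consume part of the electrophile so that the second substitution lags. The fallback sets out from 4 and comes back at 12; it fixes the metal position with an iodine instead of a C–H deprotonation. Iodination of 4 para to the hydroxyl group (NIS, TFA, MeCN; hydroxyl directs para and formyl meta to the same carbon) should give 3,4-dibromo-2-hydroxy-5-iodobenzaldehyde F1. Dakin oxidation as in step 2, through 3,4-dibromo-2-hydroxy-5-iodophenyl formate F2, should give 3,4-dibromo-5-iodobenzene-1,2-diol F3, and silylation as in step 3 should give 2,3-dibromo-1-iodo-4,5-bis(tert-butyldimethylsilyloxy)benzene F4. Iodine–magnesium exchange with iPrMgCl·LiCl (THF, −40 °C), far faster at iodine than at bromine and free of amide and amine, should give [2,3-dibromo-4,5-bis(tert-butyldimethylsilyloxy)phenyl]magnesium chloride F5 at the required carbon only. Addition of 8 as in step 4 then leads through 11 back to 12.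

Step 5. Once the phenols are free, the para-hydroxybenzyl ether may fragment through quinone methide formation under the basic fluoride, and the catechols may be oxidised by air. The fallback sets out from 12 and comes back at 13; it moves the ether formation behind the deprotection. Aqueous HF in MeCN should remove the silyl groups under acidic conditions and can be pushed on purpose to hydrolysis of the benzylic ether, giving 2,3-dibromo-4,5-dihydroxybenzyl alcohol F6. This para-hydroxybenzyl alcohol is then joined to itself by acid-catalysed dehydrative self-etherification (cat. TsOH, MeCN, 4 Å molecular sieves, rt to 40 °C, N2), the usual behaviour of para-hydroxybenzyl alcohols, which returns to 13.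

Step 1. Hydroxymethylation of the electron-poor, hindered magnesium phenoxide may be sluggish, and the intermediate benzylic alcohol may condense with unreacted phenol instead of being oxidised. The fallback sets out from 1 and comes back at 6; it brings in the ortho carbon by acyl migration instead of formylation. O-Acetylation (Ac2O, pyridine) should give 2,3-dibromophenyl acetate F7. Fries rearrangement (AlCl3, chlorobenzene, 130 °C) should move the acetyl group to the free ortho carbon, the para carbon being crowded by its bromine neighbour and the ortho product being held as a chelate, to give 1-(3,4-dibromo-2-hydroxyphenyl)ethanone F8. Dakin oxidation of this ortho-hydroxyaryl ketone (H2O2, NaOH), through 3,4-dibromo-2-hydroxyphenyl acetate F9, returns to 6.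

**Further compounds**

F1 | step 4 | 3,4-dibromo-2-hydroxy-5-iodobenzaldehyde | O=Cc1cc(I)c(Br)c(Br)c1O
F2 | step 4 | 3,4-dibromo-2-hydroxy-5-iodophenyl formate | O=COc1cc(I)c(Br)c(Br)c1O
F3 | step 4 | 3,4-dibromo-5-iodobenzene-1,2-diol | Oc1cc(I)c(Br)c(Br)c1O
F4 | step 4 | 2,3-dibromo-1-iodo-4,5-bis(tert-butyldimethylsilyloxy)benzene | CC(C)(C)[Si](C)(C)Oc1cc(I)c(Br)c(Br)c1O[Si](C)(C)C(C)(C)C
F5 | step 4 | [2,3-dibromo-4,5-bis(tert-butyldimethylsilyloxy)phenyl]magnesium chloride | Cl[Mg]c1cc(O[Si](C)(C)C(C)(C)C)c(O[Si](C)(C)C(C)(C)C)c(Br)c1Br
F6 | step 5 | 2,3-dibromo-4,5-dihydroxybenzyl alcohol | OCc1cc(O)c(O)c(Br)c1Br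
F7 | step 1 | 2,3-dibromophenyl acetate | CC(=O)Oc1cccc(Br)c1Br
F8 | step 1 | 1-(3,4-dibromo-2-hydroxyphenyl)ethanone | CC(=O)c1ccc(Br)c(Br)c1O
F9 | step 1 | 3,4-dibromo-2-hydroxyphenyl acetate | CC(=O)Oc1ccc(Br)c(Br)c1O
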